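The cyclohexanone ring is cut at C1–C6 and C2–C3. In this ring the fully substituted C1, which carries the palmitoyloxyethyl chain, sits 1,4 to the C4 carbonyl. That is the para pattern of a Diels–Alder reaction between a 2-silyloxybutadiene and a 1,1-disubstituted alkene. In one operation the cycloaddition closes the six-membered ring, creates the quaternary carbon and delivers the C4 ketone in masked form. Its precursor is a 2-substituted acrolein that already bears the palmitate ester. The formyl group activates the alkene and is later excised, the C1 hydroxyl taking its place through decarboxylative oxygenation.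

Key step: step 4

Remark on the chemistry: the target has no stereocentre (a mirror plane passes through C1 and C4), so no stereocontrol is needed. Ring atoms are numbered from C1 (carbinol carbon) to C4 (carbonyl carbon).

Step 1
Reactants: 1 butane-1,4-diol (5 equiv); 2 palmitoyl chloride
Product: 3 4-hydroxybutyl palmitate
Conditions: pyridine, THF, 0 °C to rt, slow addition of 2
Reagents that add atoms: none
Why: O-acylation by nucleophilic acyl substitution, in which the large excess of the symmetrical diol should favour the monoester statistically and the surplus water-soluble diol is washed out.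

Step 2
Reactants: 3 4-hydroxybutyl palmitate
Product: 4 4-oxobutyl palmitate
Conditions: TEMPO (2,2,6,6-tetramethylpiperidin-1-oxyl, cat.), PhI(OAc)2, CH2Cl2, rt
Reagents that add atoms: none
Why: Nitroxide-catalysed alcohol oxidation with PhI(OAc)2 as terminal oxidant should stop at the aldehyde under anhydrous conditions and leave the ester untouched.

Step 3
Reactants: 4 4-oxobutyl palmitate; 5 formaldehyde (37% aqueous)
Product: 6 3-formylbut-3-en-1-yl palmitate
Conditions: pyrrolidine (10 mol%), propionic acid (10 mol%), i-PrOH, 45 °C
Reagents that add atoms: none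
Why: Organocatalytic alpha-methylenation, in which the enamine of 4 adds to the formaldehyde-derived iminium ion (Mannich reaction) and beta-elimination of the amine should give the 2-substituted acrolein, used promptly to avoid oligomerisation.

Step 4
Reactants: 6 3-formylbut-3-en-1-yl palmitate; 7 2-(trimethylsilyloxy)buta-1,3-diene (2.5 equiv)
Product: 9 2-(1-formyl-4-oxocyclohexyl)ethyl palmitate, via silyl enol ether cycloadduct 8 (not isolated)
Conditions: BHT (2,6-di-tert-butyl-4-methylphenol, cat.), toluene, 110 °C, sealed tube; then 1 M HCl, THF, 0 °C
Reagents that add atoms: none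
Why: The electron-rich diene 7 (HOMO raised by the 2-silyloxy group) and the formyl-activated alkene of 6 (lowered LUMO) should combine in a concerted, suprafacial thermal [4+2] cycloaddition of normal electron demand, the closest known reaction type being the Diels–Alder reaction of 2-silyloxybutadienes with methacrolein and other 2-alkylacroleins. The six-membered ring closes by intermolecular [4+2] annulation in which C1–C6 and C2–C3 form in the same step. The only stereocentre that appears is C1 of the racemic enol ether 8, and it vanishes on hydrolysis because the two ring arms of C1 become identical in 9, so no stereocontrol is needed. The selectivity required is para over meta regiochemistry, secured by bonding of the diene terminus next to the silyloxy carbon (largest HOMO coefficient) to the unsubstituted CH2 of the enal (largest LUMO coefficient). The palmitate ester is inert to the heating and to the brief dilute-acid work-up, which cleaves only the silyl enol ether and unveils the C4 ketone.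

Step 5
Reactants: 9 2-(1-formyl-4-oxocyclohexyl)ethyl palmitate
Product: 10 4-oxo-1-[2-(palmitoyloxy)ethyl]cyclohexane-1-carboxylic acid
Conditions: NaClO2, NaH2PO4, 2-methylbut-2-ene, t-BuOH/H2O, rt
Reagents that add atoms: sodium chlorite, [Na+].[O-]Cl=O
Why: Pinnick oxidation, in which chlorous acid adds to the non-enolisable aldehyde and fragments to the acid while the alkene scavenges hypochlorous acid, should leave ketone and ester unchanged.

Step 6
Reactants: 10 4-oxo-1-[2-(palmitoyloxy)ethyl]cyclohexane-1-carboxylic acid
Product: 12 2-thioxopyridin-1(2H)-yl 4-oxo-1-[2-(palmitoyloxy)ethyl]cyclohexane-1-carboxylate, via acid chloride 11 (not isolated)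
Conditions: (COCl)2, DMF (cat.), CH2Cl2, 0 °C to rt; evaporate; sodium 2-thioxopyridin-1(2H)-olate (C5H4NOSNa), 4-(dimethylamino)pyridine (cat.), CH2Cl2, rt, dark
Reagents that add atoms: sodium 2-thioxopyridin-1(2H)-olate, [Na+].[O-]n1ccccc1=S; oxalyl chloride, O=C(Cl)C(=O)Cl (supplies the chlorine of 11 only)
Why: Vilsmeier-type activation to the acid chloride followed by O-acylation of the thiohydroxamate salt is the standard preparation of Barton esters from hindered tertiary acids, and the product is used crude with exclusion of light.

Step 7
Reactants: 12 2-thioxopyridin-1(2H)-yl 4-oxo-1-[2-(palmitoyloxy)ethyl]cyclohexane-1-carboxylate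
Product: 14 2-(1-hydroxy-4-oxocyclohexyl)ethyl palmitate, via tertiary hydroperoxide 13 (not isolated)
Conditions: t-BuSH (excess), O2 (bubbling), toluene, tungsten lamp, 0 °C to rt; then P(OEt)3, rt
Reagents that add atoms: dioxygen, O=O
Why: Barton decarboxylative hydroxylation, in which photolytic N–O homolysis and loss of CO2 give the tertiary C1 radical, oxygen traps it, the peroxyl radical takes hydrogen from the thiol and the thiyl radical carries the chain by attacking the thiocarbonyl of 12, after which the phosphite should reduce the hydroperoxide to the alcohol.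

Compound list
1 | butane-1,4-diol | OCCCCO | starting material
2 | palmitoyl chloride (hexadecanoyl chloride) | CCCCCCCCCCCCCCCC(=O)Cl | starting material
3 | 4-hydroxybutyl palmitate | CCCCCCCCCCCCCCCC(=O)OCCCCO | intermediate
4 | 4-oxobutyl palmitate | CCCCCCCCCCCCCCCC(=O)OCCCC=O | intermediate
5 | formaldehyde | C=O | starting material
6 | 3-formylbut-3-en-1-yl palmitate | CCCCCCCCCCCCCCCC(=O)OCCC(=C)C=O | intermediate
7 | 2-(trimethylsilyloxy)buta-1,3-diene | C=CC(=C)O[Si](C)(C)C | starting material
8 | 2-[1-formyl-4-(trimethylsilyloxy)cyclohex-3-en-1-yl]ethyl palmitate (racemic, not isolated) | CCCCCCCCCCCCCCCC(=O)OCCC1(C=O)CCC(O[Si](C)(C)C)=CC1 | intermediate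
9 | 2-(1-formyl-4-oxocyclohexyl)ethyl palmitate | CCCCCCCCCCCCCCCC(=O)OCCC1(C=O)CCC(=O)CC1 | intermediate
10 | 4-oxo-1-[2-(palmitoyloxy)ethyl]cyclohexane-1-carboxylic acid | CCCCCCCCCCCCCCCC(=O)OCCC1(C(=O)O)CCC(=O)CC1 | intermediate
11 | 2-[1-(chlorocarbonyl)-4-oxocyclohexyl]ethyl palmitate (not isolated) | CCCCCCCCCCCCCCCC(=O)OCCC1(C(=O)Cl)CCC(=O)CC1 | intermediate
12 | 2-thioxopyridin-1(2H)-yl 4-oxo-1-[2-(palmitoyloxy)ethyl]cyclohexane-1-carboxylate (Barton ester) | CCCCCCCCCCCCCCCC(=O)OCCC1(CCC(=O)CC1)C(=O)On1ccccc1=S | intermediate
13 | 2-(1-hydroperoxy-4-oxocyclohexyl)ethyl palmitate (not isolated) | CCCCCCCCCCCCCCCC(=O)OCCC1(OO)CCC(=O)CC1 | intermediate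
14 | 2-(1-hydroxy-4-oxocyclohexyl)ethyl palmitate | CCCCCCCCCCCCCCCC(=O)OCCC1(O)CCC(=O)CC1 | target

Total step count: 7
Longest linear sequence: 7 steps (from butane-1,4-diol 1 to target 14)

Steps most likely to fail

Step 4. The cycloaddition at the 1,1-disubstituted alkene may be slow. Thermal oligomerisation of the enal and protodesilylation of the diene during prolonged heating could then outrun ring formation. The fallback abandons the cycloaddition in favour of oxidative dearomatisation. It sets out from palmitoyl chloride 2 and returns to the route at target 14. Acylation of the aliphatic hydroxyl of purchased 4-(2-hydroxyethyl)phenol with 2 in dimethyl carbonate at rt without base should spare the phenol and give 4-hydroxyphenethyl palmitate F1. Oxidation of this para-alkylphenol with PhI(OAc)2 in aqueous MeCN at 0 °C should trap the phenoxenium-type intermediate with water at the para carbon and give the quinol 2-(1-hydroxy-4-oxocyclohexa-2,5-dien-1-yl)ethyl palmitate F2. Hydrogenation of both ring alkenes over Pd/C in EtOAc at rt should then give 14.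

Step 7. The radical chain may be diverted: the tertiary radical can recombine with the thiopyridyl unit before oxygen captures it. Reduction may also stall where the hydroperoxide closes reversibly onto the C4 ketone as a bicyclic peroxy hemiketal. The fallback sets out from acid 10, bypasses the thiohydroxamate ester and the hydroperoxide, and returns at target 14. Coupling of 10 with N-hydroxyphthalimide (N,N'-diisopropylcarbodiimide, 4-(dimethylamino)pyridine, CH2Cl2) should give the redox-active ester 1,3-dioxoisoindolin-2-yl 4-oxo-1-[2-(palmitoyloxy)ethyl]cyclohexane-1-carboxylate F3. Blue-light irradiation with Ru(bpy)3Cl2 (cat.), Hantzsch ester and TEMPO should bring about reductive decarboxylation and nitroxide trapping of the C1 radical, giving the alkoxyamine 2-{4-oxo-1-[(2,2,6,6-tetramethylpiperidin-1-yl)oxy]cyclohexyl}ethyl palmitate F4. Cleavage of the N–O bond with Zn in AcOH/THF at 50 °C should release 14.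

Step 3. Under the aqueous amine/acid catalysis the unbranched aldehyde may self-condense, and the catalyst may add in conjugate fashion to the newly formed enal and start oligomerisation. The fallback replaces the catalytic aqueous condensation by a stoichiometric, anhydrous Mannich–elimination sequence. It sets out from aldehyde 4 and returns at enal 6. Treatment of 4 with N,N-dimethylmethyleneiminium iodide and Et3N in CH2Cl2 at rt should give the Mannich base 4-(dimethylamino)-3-formylbutyl palmitate F5. This beta-amino aldehyde should lose dimethylamine on continued stirring with Et3N or on silica gel to give 6.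

Further compounds
F1 | step 4 | 4-hydroxyphenethyl palmitate | CCCCCCCCCCCCCCCC(=O)OCCc1ccc(O)cc1
F2 | step 4 | 2-(1-hydroxy-4-oxocyclohexa-2,5-dien-1-yl)ethyl palmitate | CCCCCCCCCCCCCCCC(=O)OCCC1(O)C=CC(=O)C=C1
F3 | step 7 | 1,3-dioxoisoindolin-2-yl 4-oxo-1-[2-(palmitoyloxy)ethyl]cyclohexane-1-carboxylate | CCCCCCCCCCCCCCCC(=O)OCCC1(CCC(=O)CC1)C(=O)ON1C(=O)c2ccccc2C1=O
F4 | step 7 | 2-{4-oxo-1-[(2,2,6,6-tetramethylpiperidin-1-yl)oxy]cyclohexyl}ethyl palmitate | CCCCCCCCCCCCCCCC(=O)OCCC1(CCC(=O)CC1)ON1C(C)(C)CCCC1(C)C
F5 | step 3 | 4-(dimethylamino)-3-formylbutyl palmitate (racemic) | CCCCCCCCCCCCCCCC(=O)OCCC(CN(C)C)C=O
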